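The synthesis rests on cutting the C4–O and C5–O bonds (C1 carries C7H2OBz, C2 is the vinylic CH, C3–C6 are the carbinols). The feature exploited is the all-cis C3–C6 tetrad on the lone cyclohexene ring. O3–H and O6–H are mutually cis and both allylic to C4=C5, so together they can hydrogen-bond an OsO4–diamine complex and steer it onto their own, more crowded face. One operation thus sets C4 and C5. The precursor is the acid-labile (3R,6S)-cyclohexa-1,4-diene-3,6-diol C7-benzoate 11. It is made from a quinone whose C4=C5 bond is masked by cyclopentadiene, resolved with a lipase, and unmasked as its bis-silyl ether.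

Key step: step 8

Locants and structure check: target locants C1–C7 are used for all intermediates, including the tricyclic ones. In the target all four ring C–O bonds lie on one face, (3S,4S,5R,6R). Compounds 11 (3R,6S) and 13 (3S,4S,5R,6R) have the matching spatial arrangement, and the change of letters at C3 and C6 is only a priority effect.

Assumption: in step 4 the lipase obeys the empirical large/medium-pocket rule for secondary alcohols, with the ring-fusion carbon as the large group; the sense is to be verified on 8 by MTPA ester analysis.

Step 1
Reactants: 1 2,5-dimethoxybenzyl alcohol; 2 benzoyl chloride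
Product: 3 2,5-dimethoxybenzyl benzoate
Conditions: Et3N, 4-(dimethylamino)pyridine (cat.), CH2Cl2, 0 °C to rt
Reagents that add atoms: none
Why: Nucleophile-catalysed O-acylation of the only free hydroxyl; carrying the hydroquinone as its dimethyl ether removes any competition from the more easily benzoylated phenolic oxygens.

Step 2
Reactants: 3 2,5-dimethoxybenzyl benzoate
Product: 4 (3,6-dioxocyclohexa-1,4-dien-1-yl)methyl benzoate [2-(benzoyloxymethyl)-1,4-benzoquinone]
Conditions: (NH4)2Ce(NO3)6 (2.5 equiv), MeCN/H2O 3:1, 0 °C
Reagents that add atoms: water, O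
Why: Oxidative demethylation of a hydroquinone dimethyl ether by tetravalent cerium (two one-electron oxidations, water attacks the ipso carbons, methanol leaves), conditions to which the benzoate ester is inert.

Step 3
Reactants: 4 (3,6-dioxocyclohexa-1,4-dien-1-yl)methyl benzoate; 5 cyclopentadiene (cracked from its commercial dimer just before use)
Product: 7 (±)-[(1S*,4R*,4aS*,5S*,8R*,8aR*)-5,8-dihydroxy-1,4,4a,5,8,8a-hexahydro-1,4-methanonaphthalen-6-yl]methyl benzoate, via endo enedione adduct 6 (not isolated)
Conditions: 5 (1.05 equiv), MeOH, 0 °C, dark; then CeCl3·7H2O, NaBH4, −40 to 0 °C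
Reagents that add atoms: none
Why: One-pot Diels–Alder/Luche sequence: cyclopentadiene adds to the unsubstituted, less hindered C4=C5 bond of 4 under the Alder endo rule to give the cis-fused enedione 6, whose two carbonyls are then reduced 1,2 by the cerium-modified borohydride from the convex face carrying the ring-fusion hydrogens, so that O3 and O6 end up on the concave face and cis to each other (racemic at this stage).

Step 4
Reactants: 7 (±)-tricyclic diol C7-benzoate
Product: 8 [(1S,4R,4aS,5S,8R,8aR)-5,8-dihydroxy-1,4,4a,5,8,8a-hexahydro-1,4-methanonaphthalen-6-yl]methyl benzoate (3R,6S in target locants)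
Conditions: Burkholderia cepacia lipase (Amano PS, immobilised), vinyl acetate, t-BuOMe, 30 °C, stopped at ca. 55% conversion; chromatography
Reagents that add atoms: none
Why: Lipase-catalysed kinetic resolution by irreversible transesterification: the enzyme should acetylate the unhindered O3–H of the antipode, whose C3 has the fast-reacting shape (ring-fusion carbon large, vinylic CH medium), whereas in 8 that shape occurs only at C6, which is screened by the C1 side chain, so 8 stays free and gains enantiopurity once conversion passes one half, fixing the absolute configuration of C3 and C6.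

Step 5
Reactants: 8 enantiopure tricyclic diol C7-benzoate
Product: 9 3,6-bis(triethylsilyl) ether of 8
Conditions: Et3SiOTf (2.5 equiv), 2,6-lutidine, CH2Cl2, −78 to 0 °C
Reagents that add atoms: triethylsilyl triflate, CC[Si](CC)(CC)OS(=O)(=O)C(F)(F)F
Why: Silyl ether formation with a silyl triflate, reactive enough for the two concave-face hydroxyls, while the lutidine buffer prevents acid-induced transannular etherification onto the norbornene alkene; no stereocentre is touched.

Step 6
Reactants: 9 bis(triethylsilyl) ether of the tricyclic diol
Product: 10 [(3R,6S)-3,6-bis(triethylsilyloxy)cyclohexa-1,4-dien-1-yl]methyl benzoate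
Conditions: Ph2O, reflux (ca. 259 °C), N2 sweep, base-washed glass, 30–60 min
Reagents that add atoms: none
Why: Thermal retro-Diels–Alder cycloreversion, driven by entropy and by removal of volatile cyclopentadiene, erases the four auxiliary stereocentres and unveils C4=C5 while C3 and C6 stay untouched; the silyl caps take away the free bis-allylic hydroxyls that would dehydrate to a phenol at this temperature.

Step 7
Reactants: 10 bis(triethylsilyloxy)cyclohexadiene C7-benzoate
Product: 11 [(3R,6S)-3,6-dihydroxycyclohexa-1,4-dien-1-yl]methyl benzoate
Conditions: Bu4NF/AcOH (1:1, 2.5 equiv), THF, 0 °C; short Et3N-deactivated silica plug; used at once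
Reagents that add atoms: none
Why: Fluoride-mediated desilylation under acetic acid buffering runs close to neutral, so neither acid-catalysed dehydration of the arene-hydrate-like diol nor alkoxide-driven benzoyl migration from O7 to O6 is triggered, and no stereocentre is touched.

Step 8
Reactants: 11 [(3R,6S)-3,6-dihydroxycyclohexa-1,4-dien-1-yl]methyl benzoate
Product: 13 [(3S,4S,5R,6R)-3,4,5,6-tetrahydroxycyclohex-1-en-1-yl]methyl benzoate, via osmate ester TMEDA chelate 12 (not isolated)
Conditions: OsO4 (1.0 equiv), Me2NCH2CH2NMe2 (1.05 equiv), CH2Cl2, −78 °C; then Na2SO3, pH 7 phosphate buffer/THF, 45 °C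
Reagents that add atoms: osmium tetroxide, O=[Os](=O)(=O)=O
Why: Chelation by the diamine turns octavalent OsO4 into an electron-rich complex whose oxo ligands are good hydrogen-bond acceptors; in non-coordinating CH2Cl2 the C3 and C6 hydroxyls of 11 both bind it and hold it on their own face, where a concerted suprafacial [3+2] cycloaddition to C4=C5 gives the hexavalent osmate chelate 12, which sulfite then cleaves at the Os–O bonds. The closest known reaction type is the stoichiometric OsO4/TMEDA syn-dihydroxylation of cyclic allylic alcohols. No ring of the product is closed; only the transient five-membered osmate ring forms, by cycloaddition. C4 (S) and C5 (R) are both dictated by C3 and C6: syn addition makes the two new oxygens cis to each other, and the double hydrogen bond places them cis to O3 and O6, against the usual anti preference of allylic oxygen substituents. Site selectivity for C4=C5 over C1=C2, which is flanked by the same two hydroxyls, rests on its lower substitution toward the bulky chelated reagent and on the extra inductive deactivation of C1=C2 by the allylic benzoate, helped by a single equivalent of an oxidant that does not turn over. The amine-buffered medium at −78 °C also keeps the bis-allylic diol from dehydrating before it reacts.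

Step 9
Reactants: 13 all-cis tetrol C7-benzoate
Product: 14 [(3S,4R,5R,6R)-5,6-dihydroxy-3,4-(isopropylidenedioxy)cyclohex-1-en-1-yl]methyl benzoate (3,4-acetonide of 13; spatial arrangement unchanged)
Conditions: 2-methoxypropene (1.1 equiv), pyridinium p-toluenesulfonate (cat.), DMF, 0 °C
Reagents that add atoms: 2-methoxypropene, C=C(C)OC
Why: Kinetic acetonation by enol-ether transketalisation: the reagent should be captured first by the most accessible hydroxyl, the allylic O3–H next to the unsubstituted C2, and the mixed ketal closes on the cis O4–H, whereas O6–H is screened by the C1 side chain and one equivalent of reagent limits double ketalisation.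

Step 10
Reactants: 14 3,4-acetonide 5,6-diol; 2 benzoyl chloride
Product: 15 [(3S,4S,5R,6R)-5-(benzoyloxy)-6-hydroxy-3,4-(isopropylidenedioxy)cyclohex-1-en-1-yl]methyl benzoate
Conditions: 2 (1.1 equiv), Ph2BOCH2CH2NH2 (10 mol %), i-Pr2NEt, MeCN, rt
Reagents that add atoms: none
Why: Borinic-acid-catalysed regioselective acylation of a cis-1,2-diol: the tetracoordinate borinate of the O5/O6 pair should be benzoylated at the equatorial, less crowded O5, because allylic 1,2-strain with the C1 side chain keeps O6 pseudoaxial and shielded; no C–O bond breaks, so the configuration is retained.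

Step 11
Reactants: 15 3,4-acetonide 5,7-dibenzoate
Product: 16 [(3S,4S,5R,6R)-5-(benzoyloxy)-3,4,6-trihydroxycyclohex-1-en-1-yl]methyl benzoate (target)
Conditions: CF3CO2H/H2O 9:1, CH2Cl2, 0 °C
Reagents that add atoms: none
Why: Acid-catalysed ketal hydrolysis, under which benzoates neither cleave nor migrate at 0 °C, frees O3–H and O4–H with all four stereocentres intact.

Compound list
1 | 2,5-dimethoxybenzyl alcohol | COc1ccc(OC)c(CO)c1 | starting material
2 | benzoyl chloride | O=C(Cl)c1ccccc1 | starting material
3 | 2,5-dimethoxybenzyl benzoate | COc1ccc(OC)c(COC(=O)c2ccccc2)c1 | intermediate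
4 | (3,6-dioxocyclohexa-1,4-dien-1-yl)methyl benzoate | O=C(OCC1=CC(=O)C=CC1=O)c1ccccc1 | intermediate
5 | cyclopentadiene | C1=CC=CC1 | starting material
6 | (±)-endo adduct, [(1S*,4R*,4aS*,8aR*)-5,8-dioxo-1,4,4a,5,8,8a-hexahydro-1,4-methanonaphthalen-6-yl]methyl benzoate (racemate; enantiomer carried forward is drawn; not isolated) | O=C(OCC1=CC(=O)[C@@H]2[C@@H]3C=C[C@@H](C3)[C@@H]2C1=O)c1ccccc1 | intermediate
7 | (±)-tricyclic diol, both hydroxyls on the concave face, syn to the etheno bridge and cis to each other (racemate; enantiomer carried forward is drawn) | O=C(OCC1=C[C@H](O)[C@@H]2[C@@H]3C=C[C@@H](C3)[C@@H]2[C@@H]1O)c1ccccc1 | intermediate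
8 | (1S,4R,4aS,5S,8R,8aR)-tricyclic diol C7-benzoate, single enantiomer | O=C(OCC1=C[C@H](O)[C@@H]2[C@@H]3C=C[C@@H](C3)[C@@H]2[C@@H]1O)c1ccccc1 | intermediate
9 | bis(triethylsilyl) ether of 8 | O=C(OCC1=C[C@H](O[Si](CC)(CC)CC)[C@@H]2[C@@H]3C=C[C@@H](C3)[C@@H]2[C@@H]1O[Si](CC)(CC)CC)c1ccccc1 | intermediate
10 | [(3R,6S)-3,6-bis(triethylsilyloxy)cyclohexa-1,4-dien-1-yl]methyl benzoate | O=C(OCC1=C[C@H](O[Si](CC)(CC)CC)C=C[C@@H]1O[Si](CC)(CC)CC)c1ccccc1 | intermediate
11 | [(3R,6S)-3,6-dihydroxycyclohexa-1,4-dien-1-yl]methyl benzoate (precursor of the key step) | O=C(OCC1=C[C@H](O)C=C[C@@H]1O)c1ccccc1 | intermediate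
12 | cyclic O4,O5-osmate ester of hexavalent osmium chelated by TMEDA, on the face of O3 and O6 (not isolated) | O=C(OCC1=C[C@H](O)[C@@H]2O[Os-2]3(=O)(=O)([N+](C)(C)CC[N+]3(C)C)O[C@@H]2[C@@H]1O)c1ccccc1 | intermediate
13 | [(3S,4S,5R,6R)-3,4,5,6-tetrahydroxycyclohex-1-en-1-yl]methyl benzoate (product of the key step) | O=C(OCC1=C[C@H](O)[C@H](O)[C@H](O)[C@@H]1O)c1ccccc1 | intermediate
14 | 3,4-O-isopropylidene derivative of 13 | O=C(OCC1=C[C@@H]2OC(C)(C)O[C@@H]2[C@H](O)[C@@H]1O)c1ccccc1 | intermediate
15 | 5-O-benzoyl-3,4-O-isopropylidene derivative of 13 | O=C(OCC1=C[C@@H]2OC(C)(C)O[C@@H]2[C@H](OC(=O)c2ccccc2)[C@@H]1O)c1ccccc1 | intermediate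
16 | [(3S,4S,5R,6R)-5-(benzoyloxy)-3,4,6-trihydroxycyclohex-1-en-1-yl]methyl benzoate | O=C(OCC1=C[C@H](O)[C@H](O)[C@H](OC(=O)c2ccccc2)[C@@H]1O)c1ccccc1 | target

Total step count: 11. Longest linear sequence: 11 (from 1).

Steps most likely to fail

1. Step 8.
- What may go wrong: the oxidant may leak to the open face if hydrogen bonding is weakened (for instance by an O6–H contact with the C7 ester carbonyl). It may also attack C1=C2, or the diol may dehydrate before it is consumed.
- Fallback: it sets out from 10 and comes back at 16. It keeps the same two C–O bonds but replaces reagent delivery by a double inversion (Woodward variant of the Prévost reaction).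
- First stage: I2 and AgO2CPh in benzene attack C4=C5 of 10 on the face anti to both silyloxy groups. Benzoate then opens the iodonium ion from the silyloxy face to give the trans-iodo benzoate F1.
- Second stage: silver-assisted loss of iodide, with participation of the neighbouring benzoate, builds a cis-fused benzoxonium ion on the silyloxy face. Added water collapses it to the cis-hydroxy benzoate F2.
- Regiochemistry and end: the C4-ester isomer arises from the same cation, is separated, and is fed back by base-catalysed 1,2-acyl shift. Buffered fluoride as in step 7 then gives 16 directly, bypassing 11–15.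

2. Step 6.
- What may go wrong: cycloreversion of an unactivated norbornene needs a temperature at which side reactions begin to compete. These are aromatisation of the diene by loss of hydrogen or silanol and a [3,3] shift of the allylic benzoate.
- Fallback: it sets out from 4 and comes back at 10. It changes the mask rather than the heating.
- Sequence: 6,6-dimethylfulvene adds to C4=C5 of 4 to give the endo fulvene adduct F3. Luche reduction and the resolution of step 4 give the isopropylidene-bridged diol F4. Silylation as in step 5 gives its bis(triethylsilyl) ether F5.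
- Advantage: cycloreversion of F5 releases a cross-conjugated, stabilised diene. It should therefore proceed well below the temperature of step 6 (refluxing mesitylene or 1,2-dichlorobenzene) to give 10.

3. Step 9.
- What may go wrong: ketalisation may occur at the O5/O6 or O4/O5 pair or twice, and the ketal may migrate under acid catalysis.
- Fallback: it sets out from 13 and comes back at 16. It replaces the diol mask by a single bulky ether.
- Sequence: t-BuMe2SiCl and imidazole (DMF, −20 °C) should silylate the least hindered O3–H to give the 3-O-silyl triol F6. In F6, O5–H is the only equatorial hydroxyl and the only one without a bulky neighbour.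
- Benzoylation and end: both remaining cis-diol pairs (O4/O5 and O5/O6) funnel benzoylation with 2 onto O5, whether through the Bu2SnO stannylene or through borinate catalysis. This gives the 3-O-silyl 5-benzoate F7, and HF·pyridine (THF, 0 °C) then gives 16.

Further compounds
F1 | step 8 | trans-iodo benzoate: iodine at C4 anti, benzoate at C5 syn to the two silyloxy groups | O=C(OCC1=C[C@H](O[Si](CC)(CC)CC)[C@@H](I)[C@H](OC(=O)c2ccccc2)[C@@H]1O[Si](CC)(CC)CC)c1ccccc1
F2 | step 8 | all-cis 4-hydroxy 5-benzoate 3,6-bis(triethylsilyl) ether | O=C(OCC1=C[C@H](O[Si](CC)(CC)CC)[C@H](O)[C@H](OC(=O)c2ccccc2)[C@@H]1O[Si](CC)(CC)CC)c1ccccc1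
F3 | step 6 | endo adduct of 4 and 6,6-dimethylfulvene (9-isopropylidene analogue of 6; racemate, enantiomer carried forward drawn) | O=C(OCC1=CC(=O)[C@@H]2[C@@H]3C=C[C@@H](C3=C(C)C)[C@@H]2C1=O)c1ccccc1
F4 | step 6 | 9-isopropylidene analogue of 8 (made racemic, then resolved) | O=C(OCC1=C[C@H](O)[C@@H]2[C@@H]3C=C[C@@H](C3=C(C)C)[C@@H]2[C@@H]1O)c1ccccc1
F5 | step 6 | bis(triethylsilyl) ether of F4 | O=C(OCC1=C[C@H](O[Si](CC)(CC)CC)[C@@H]2[C@@H]3C=C[C@@H](C3=C(C)C)[C@@H]2[C@@H]1O[Si](CC)(CC)CC)c1ccccc1
F6 | step 9 | 3-O-(tert-butyldimethylsilyl) derivative of 13 | O=C(OCC1=C[C@H](O[Si](C)(C)C(C)(C)C)[C@H](O)[C@H](O)[C@@H]1O)c1ccccc1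
F7 | step 9 | 3-O-(tert-butyldimethylsilyl) derivative of 16 | O=C(OCC1=C[C@H](O[Si](C)(C)C(C)(C)C)[C@H](O)[C@H](OC(=O)c2ccccc2)[C@@H]1O)c1ccccc1
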